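**Retrosynthetic overview**
- The aryl ether is made last, by Mitsunobu coupling of purchased umbelliferone with the primary hydroxyl of a drimane-type 3,11-diol.
- The diol comes from a bicyclic 3-keto-11-aldehyde by one bulky-hydride reduction, which gives the CH2OH group and the axial 3-OH together.
- The keto aldehyde comes from an acyclic keto enal bearing a terminal vinylallene, by a catalytic enantioselective intramolecular Diels–Alder reaction. Bonds C5–C10 and C8–C9 form, rings A and B close in the same step, C5/C9/C10 are set, and the C6=C7/C8=CH2 diene is delivered as such.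
- The keto enal comes from an acyclic diol (double oxidation), which comes from a gem-dimethyl homopropargylic alcohol (alkyne to vinylallene), which comes from the C6 aldehyde of geranyl acetate plus a dimethylallenylzinc reagent.
- Ring order: no ring exists until the cycloaddition, then both carbocycles form at once; the coumarin is bought intact.

Assumption: drimane numbering is used (C3 carbinol, C4 CMe2, C5/C10 ring fusion with 10-Me, C6=C7, C8=C12H2, C9–C11H2–OAr) and is kept for the same carbons in the acyclic precursors; the target is then 3S,5S,9R,10R with the 3-OH axial (cis to 5-H, trans to 10-Me).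

**Route**

Step 1
Reactants: 1 geranyl acetate, (2E)-3,7-dimethylocta-2,6-dien-1-yl acetate
Product: 3 (2E)-3-methyl-6-oxohex-2-en-1-yl acetate, via secondary ozonide 2 (not isolated)
Conditions: O3 (1.0 equiv, Sudan III end point), CH2Cl2, −78 °C; then Me2S, −78 °C → rt
Reagents that add atoms: ozone, [O-][O+]=O
Why: Chemoselective ozonolysis (Criegee mechanism): the isolated trisubstituted 6,7-alkene is far more electron-rich than the 2,3-alkene deactivated by the allylic acetate, so one equivalent of ozone cleaves only the former and the (E)-alkene is kept; no stereocentre is formed.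

Step 2
Reactants: 3 (2E)-3-methyl-6-oxohex-2-en-1-yl acetate; 4 3-chloro-3-methylbut-1-yne
Product: 7 rac-(2E)-3,7,7-trimethylnon-2-en-8-yne-1,6-diol, via allenylzinc chloride 5 (not isolated), via hydroxy acetate 6 (not isolated)
Conditions: Zn dust (TMSCl-activated), THF, 0 °C → rt; then MeOH, K2CO3 (cat.), rt
Reagents that add atoms: 3-chloro-3-methylbut-1-yne (4), CC(C)(Cl)C#C
Why: Barbier-type propargylation: zinc inserts into the tertiary propargylic chloride to give allenylzinc 5, which adds to the aldehyde through a cyclic SE2' transition state at its dimethyl-substituted terminus to give the α,α-dimethyl homopropargylic alcohol 6, and K2CO3/MeOH transesterification frees the allylic alcohol in the same pot; the carbinol centre (C3) is deliberately racemic because step 4 erases it.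

Step 3
Reactants: 7 rac-(2E)-3,7,7-trimethylnon-2-en-8-yne-1,6-diol; 8 methyl prop-2-yn-1-yl carbonate
Product: 10 rac-(2E,8E)-3,7,7-trimethyldodeca-2,8,10,11-tetraene-1,6-diol, via alkenyl pinacolboronate 9 (not isolated)
Conditions: B2pin2, MeOH, CuCl/Xantphos/NaOtBu (cat.), THF, rt; then 8, Pd(PPh3)4 (cat.), 50 °C
Reagents that add atoms: methyl prop-2-yn-1-yl carbonate (8), COC(=O)OCC#C
Why: Copper-catalysed protoboration (syn-addition of Cu–Bpin with boron at the unhindered alkyne terminus, then protonation by MeOH) gives the (E)-alkenylboronate 9 and tolerates both hydroxyls, and Suzuki–Miyaura coupling with the propargylic carbonate (SN2' oxidative addition to an allenyl–Pd–OMe species with loss of CO2, base-free transmetalation) gives the terminal vinylallene with retention of the (E)-alkene; no stereocentre is formed.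

Step 4
Reactants: 10 rac-(2E,8E)-3,7,7-trimethyldodeca-2,8,10,11-tetraene-1,6-diol
Product: 11 (2E,8E)-3,7,7-trimethyl-6-oxododeca-2,8,10,11-tetraenal
Conditions: Dess–Martin periodinane (2.4 equiv), pyridine, CH2Cl2, 0 °C → rt; used at once
Reagents that add atoms: none
Why: Dess–Martin oxidation converts the allylic primary alcohol into the (E)-enal and the secondary alcohol into the ketone in one operation under buffered conditions that leave the vinylallene intact; it erases the racemic carbinol centre, and the ketone cannot conjugate because C4 is quaternary.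

Step 5
Reactants: 11 (2E,8E)-3,7,7-trimethyl-6-oxododeca-2,8,10,11-tetraenal
Product: 12 (1R,4aS,8aR)-5,5,8a-trimethyl-2-methylidene-6-oxo-1,2,4a,5,6,7,8,8a-octahydronaphthalene-1-carbaldehyde
Conditions: (S)-o-tolyl-CBS oxazaborolidine (20 mol %), Tf2NH (18 mol %), CH2Cl2, −78 → −20 °C; Et3N quench
Reagents that add atoms: none
Why: Proposed new method: the closest known reactions are the chiral oxazaborolidinium-catalysed enantioselective intramolecular Diels–Alder reaction of trienals and the intramolecular Diels–Alder reaction of vinylallenes; here the cationic boron binds the formyl group (formyl C–H···O contact) of the s-trans (E)-enal and its carbinol phenyl group covers the C9-Si/C10-Re face, so the vinylallene diene (C5=C6–C7=C8) adds to the C9-Re/C10-Si face through the endo (CHO under the diene) transition state, forming C5–C10 and C8–C9 and both rings at once, which gives the trans ring fusion (5-H anti to 10-Me), keeps 10-Me and 9-CHO cis from the (E)-enal, and leaves C6=C7 and C8=CH2 in place directly.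

Step 6
Reactants: 12 (1R,4aS,8aR)-5,5,8a-trimethyl-2-methylidene-6-oxo-1,2,4a,5,6,7,8,8a-octahydronaphthalene-1-carbaldehyde
Product: 13 (2S,4aR,5R,8aS)-5-(hydroxymethyl)-1,1,4a-trimethyl-6-methylidene-1,2,3,4,4a,5,6,8a-octahydronaphthalen-2-ol
Conditions: L-Selectride (2.5 equiv), THF, −78 °C (12 added to the hydride); then H2O
Reagents that add atoms: none
Why: Substrate-controlled hydride reduction: L-Selectride reduces the aldehyde to CH2OH and, as a bulky hydride, attacks the 4,4-dimethyl-3-ketone along the equatorial trajectory (the axial approach is blocked by the syn-axial 1-H and 5-H), giving the axial 3S alcohol, as is known for 4,4-dimethyl-3-oxo terpenoids; the cold inverse addition avoids enolisation at C9.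

Step 7
Reactants: 13 (2S,4aR,5R,8aS)-5-(hydroxymethyl)-1,1,4a-trimethyl-6-methylidene-1,2,3,4,4a,5,6,8a-octahydronaphthalen-2-ol; 14 umbelliferone (7-hydroxy-2H-chromen-2-one)
Product: 15 7-{[(1R,4aS,6S,8aR)-6-hydroxy-5,5,8a-trimethyl-2-methylidene-1,2,4a,5,6,7,8,8a-octahydronaphthalen-1-yl]methoxy}-2H-chromen-2-one
Conditions: PPh3, DIAD, THF, 0 °C → rt
Reagents that add atoms: umbelliferone (14), O=c1ccc2ccc(O)cc2o1
Why: Mitsunobu etherification: the acidic phenol (pKa about 7.8) is alkylated by the alkoxyphosphonium ion of the primary alcohol, while the axial neopentylic 3-OH is too hindered to be activated, so no protecting group is needed and no stereocentre is touched.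

**Compound list**

1 | geranyl acetate, (2E)-3,7-dimethylocta-2,6-dien-1-yl acetate | CC(=O)OC/C=C(\C)CCC=C(C)C | starting material
2 | secondary ozonide, (2E)-5-(5,5-dimethyl-1,2,4-trioxolan-3-yl)-3-methylpent-2-en-1-yl acetate (racemic at the ring carbon) | CC(=O)OC/C=C(\C)CCC1OOC(C)(C)O1 | intermediate
3 | (2E)-3-methyl-6-oxohex-2-en-1-yl acetate | CC(=O)OC/C=C(\C)CCC=O | intermediate
4 | 3-chloro-3-methylbut-1-yne | CC(C)(Cl)C#C | starting material
5 | allenylzinc chloride, (3-methylbuta-1,2-dien-1-yl)zinc chloride | CC(C)=C=C[Zn]Cl | intermediate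
6 | hydroxy acetate, rac-(2E)-6-hydroxy-3,7,7-trimethylnon-2-en-8-yn-1-yl acetate | CC(=O)OC/C=C(\C)CCC(O)C(C)(C)C#C | intermediate
7 | rac-(2E)-3,7,7-trimethylnon-2-en-8-yne-1,6-diol | OC/C=C(\C)CCC(O)C(C)(C)C#C | intermediate
8 | methyl prop-2-yn-1-yl carbonate | COC(=O)OCC#C | starting material
9 | alkenyl pinacolboronate, rac-(2E,8E)-3,7,7-trimethyl-9-(4,4,5,5-tetramethyl-1,3,2-dioxaborolan-2-yl)nona-2,8-diene-1,6-diol | OC/C=C(\C)CCC(O)C(C)(C)/C=C/B1OC(C)(C)C(C)(C)O1 | intermediate
10 | rac-(2E,8E)-3,7,7-trimethyldodeca-2,8,10,11-tetraene-1,6-diol | OC/C=C(\C)CCC(O)C(C)(C)/C=C/C=C=C | intermediate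
11 | (2E,8E)-3,7,7-trimethyl-6-oxododeca-2,8,10,11-tetraenal (achiral) | O=C/C=C(\C)CCC(=O)C(C)(C)/C=C/C=C=C | intermediate
12 | (1R,4aS,8aR)-5,5,8a-trimethyl-2-methylidene-6-oxo-1,2,4a,5,6,7,8,8a-octahydronaphthalene-1-carbaldehyde (trans-fused; CHO cis to angular Me) | C=C1C=C[C@@H]2C(C)(C)C(=O)CC[C@@]2(C)[C@@H]1C=O | intermediate
13 | (2S,4aR,5R,8aS)-5-(hydroxymethyl)-1,1,4a-trimethyl-6-methylidene-1,2,3,4,4a,5,6,8a-octahydronaphthalen-2-ol (axial secondary OH) | C=C1C=C[C@@H]2C(C)(C)[C@@H](O)CC[C@@]2(C)[C@@H]1CO | intermediate
14 | umbelliferone, 7-hydroxy-2H-chromen-2-one | O=c1ccc2ccc(O)cc2o1 | starting material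
15 | 7-{[(1R,4aS,6S,8aR)-6-hydroxy-5,5,8a-trimethyl-2-methylidene-1,2,4a,5,6,7,8,8a-octahydronaphthalen-1-yl]methoxy}-2H-chromen-2-one | C=C1C=C[C@@H]2C(C)(C)[C@@H](O)CC[C@@]2(C)[C@@H]1COc1ccc2ccc(=O)oc2c1 | target

**Totals and risks**

Total steps: 7. Longest linear sequence: 7 steps (geranyl acetate to the target).

The three steps most likely to fail are steps 5, 3 and 7.

Step 5 is the largest risk. The dienophile is a β,β-disubstituted enal, and the new C5–C10 bond joins a neopentyl carbon to a quaternary one with a syn-axial Me/Me contact developing. The ring ketone can compete for the catalyst, the vinylallene is acid-sensitive, and a racemic background reaction or the cis-fused (exo) adduct would lower the selectivity. The facial sense is derived from the catalyst model, not from a measured case; if it proved opposite, the (R)-catalyst would be used.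

The fallback moves stereocontrol to a covalently bound auxiliary and sets out from 11. Pinnick oxidation (NaClO2, NaH2PO4, 2-methylbut-2-ene) gives the tetraenoic acid F1. This is coupled (PivCl, Et3N; then lithiated (4R)-4-benzyl-1,3-oxazolidin-2-one) to the N-acyl oxazolidinone F2. Me2AlCl (2.5 equiv, CH2Cl2, −30 °C) promotes the same vinylallene cycloaddition through the chelated s-cis imide: the diene adds anti to the benzyl group (again the C9-Re face) in the endo mode, giving the trans-fused cycloadduct imide F3. L-Selectride at −78 °C reduces the ring ketone to the axial hydroxy imide F4, and LiBH4 cleaves the auxiliary reductively to the primary alcohol. The fallback comes back to the route at 13.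

Step 3 runs two catalytic cycles in one pot. The protoboration could give some internal boronate, the allenyl–palladium intermediate could couple at its propargyl terminus, and the vinylallene can dimerise on warming.

The fallback reverses the polarity of the coupling and sets out from 7. Hydrozirconation (Cp2Zr(H)Cl, 3.3 equiv to cover both hydroxyls, THF, rt) followed by iodine gives the vinyl iodide F5. Stille coupling of F5 with commercial tributyl(propa-1,2-dien-1-yl)stannane (Pd2(dba)3, AsPh3, CuI, DMF, rt) gives the vinylallene. The fallback comes back at 10.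

Step 7 puts an alkoxyphosphonium ion on a β-branched primary carbon next to the quaternary C10. Substitution may be slow, and loss of the allylic 9-H toward a triene can compete.

The fallback forms the aryl–oxygen bond instead of the alkyl–oxygen bond and sets out from 13. Palladium-catalysed C–O cross-coupling of the primary alcohol with commercial 7-bromo-2H-chromen-2-one (t-BuBrettPhos Pd G3, Cs2CO3, toluene, 80 °C) never makes C11 an electrophile, and the hindered axial secondary alcohol does not compete. It arrives directly at 15 and makes no new compound (F0).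

**Further compounds**

F1 | step 5 | (2E,8E)-3,7,7-trimethyl-6-oxododeca-2,8,10,11-tetraenoic acid | OC(=O)/C=C(\C)CCC(=O)C(C)(C)/C=C/C=C=C
F2 | step 5 | (4R)-4-benzyl-3-[(2E,8E)-3,7,7-trimethyl-6-oxododeca-2,8,10,11-tetraenoyl]-1,3-oxazolidin-2-one | O=C(/C=C(\C)CCC(=O)C(C)(C)/C=C/C=C=C)N1[C@H](Cc2ccccc2)COC1=O
F3 | step 5 | (4R)-4-benzyl-3-{[(1R,4aS,8aR)-5,5,8a-trimethyl-2-methylidene-6-oxo-1,2,4a,5,6,7,8,8a-octahydronaphthalen-1-yl]carbonyl}-1,3-oxazolidin-2-one | C=C1C=C[C@@H]2C(C)(C)C(=O)CC[C@@]2(C)[C@@H]1C(=O)N1[C@H](Cc2ccccc2)COC1=O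
F4 | step 5 | (4R)-4-benzyl-3-{[(1R,4aS,6S,8aR)-6-hydroxy-5,5,8a-trimethyl-2-methylidene-1,2,4a,5,6,7,8,8a-octahydronaphthalen-1-yl]carbonyl}-1,3-oxazolidin-2-one | C=C1C=C[C@@H]2C(C)(C)[C@@H](O)CC[C@@]2(C)[C@@H]1C(=O)N1[C@H](Cc2ccccc2)COC1=O
F5 | step 3 | rac-(2E,8E)-9-iodo-3,7,7-trimethylnona-2,8-diene-1,6-diol | OC/C=C(\C)CCC(O)C(C)(C)/C=C/I
F0 | step 7 | none | none
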